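The 2‑methyl‑6‑alkyl‑1,4‑benzoquinone ring is built last instead of being carried through the synthesis. With ring atoms numbered C1(=O) between C2 (methyl) and C6 (side chain), and C4(=O) between C3–H and C5–H, a Dötz benzannulation joins three pieces. A terminal alkyne that already holds the complete (10′S,11′S)‑diol tetraprenyl chain supplies C5 and C6. An (E)‑propenyl(methoxy)carbene pentacarbonylchromium complex supplies C4, C3, C2 and the methyl group, and one CO ligand supplies C1. In one operation the step forms the C4–C5 and C1–C2 bonds (CO insertion adds C6–C1), and oxidative work‑up delivers the quinone. It exploits the fact that both ring substituents flank the same carbonyl, C1.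

Key step: step 9

Remark: side‑chain atoms are numbered C1′–C16′ from the ring; carbonyl ligands on chromium are written Cr=C=O in the SMILES; compounds 1, 5, 13 and 14 and LiC≡CSiMe3 (THF solution) are taken to be commercial.

Step 1
Reactants: 1 geranyl bromide [(2E)‑1‑bromo‑3,7‑dimethylocta‑2,6‑diene]
Product: 2 [(4E)‑5,9‑dimethyldeca‑4,8‑dien‑1‑yn‑1‑yl]trimethylsilane
Conditions: LiC≡CSiMe3 (1.2 equiv, 0.5 M in THF), THF/DMPU, −78 °C to rt
Reagents that add atoms: lithium (trimethylsilyl)acetylide, [Li]C#C[Si](C)(C)C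
Why: SN2 alkylation of a lithium acetylide by a primary allylic bromide should give the skipped enyne with the E olefin untouched, and the silyl cap keeps the alkyne C–H out of the later organometallic step.

Step 2
Reactants: 2 [(4E)‑5,9‑dimethyldeca‑4,8‑dien‑1‑yn‑1‑yl]trimethylsilane
Product: 3 (2E,6E)‑2,6‑dimethyl‑10‑(trimethylsilyl)deca‑2,6‑dien‑9‑yn‑1‑ol
Conditions: SeO2 (0.3 equiv), t‑BuOOH (3 equiv), salicylic acid (0.1 equiv), CH2Cl2, 0 °C to rt
Reagents that add atoms: tert‑butyl hydroperoxide, CC(C)(C)OO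
Why: Riley allylic oxidation (ene reaction with SeO2, then [2,3]‑sigmatropic shift) should hydroxylate the (E)‑methyl group of the terminal, least hindered trisubstituted olefin and give the E allylic alcohol.

Step 3
Reactants: 3 (2E,6E)‑2,6‑dimethyl‑10‑(trimethylsilyl)deca‑2,6‑dien‑9‑yn‑1‑ol
Product: 4 [(4E,8E)‑10‑bromo‑5,9‑dimethyldeca‑4,8‑dien‑1‑yn‑1‑yl]trimethylsilane
Conditions: PBr3 (0.4 equiv), Et2O, −10 °C
Reagents that add atoms: phosphorus tribromide, BrP(Br)Br
Why: SN2 displacement on the bromophosphite of a primary allylic alcohol at low temperature should give the allylic bromide without allylic transposition or loss of olefin geometry.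

Step 4
Reactants: 5 nerol [(2Z)‑3,7‑dimethylocta‑2,6‑dien‑1‑ol]
Product: 6 (2R,3S)‑2,3‑epoxynerol {[(2R,3S)‑3‑methyl‑3‑(4‑methylpent‑3‑en‑1‑yl)oxiran‑2‑yl]methanol}
Conditions: Ti(OiPr)4 (10 mol %), D‑(−)‑diethyl tartrate (14 mol %), t‑BuOOH (2 equiv, anhydrous), 4 Å molecular sieves, CH2Cl2, −20 °C
Reagents that add atoms: tert‑butyl hydroperoxide, CC(C)(C)OO
Why: Sharpless asymmetric epoxidation acts only on the allylic‑alcohol olefin and, with D‑(−)‑tartrate, should deliver oxygen to the face that gives the (2R,3S) cis‑epoxide (the mirror image of the L‑(+)‑tartrate product), which sets both stereocentres.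

Step 5
Reactants: 6 (2R,3S)‑2,3‑epoxynerol
Product: 8 (2R,3S)‑3,7‑dimethyl‑1‑(phenylsulfanyl)oct‑6‑ene‑2,3‑diol, via Payne‑rearranged terminal epoxide 7 (not isolated)
Conditions: PhSH (1.5 equiv, slow addition), 0.5 M aq. NaOH, t‑BuOH, 70 °C
Reagents that add atoms: benzenethiol, Sc1ccccc1
Why: Payne rearrangement (the C1 alkoxide opens the epoxide at C2 with inversion) followed by irreversible thiolate opening of terminal epoxide 7 at C1 should give the 1‑sulfanyl‑2,3‑diol with C2 inverted once and C3 untouched, which is the relative configuration of the target diol; direct attack on 6 is blocked at quaternary C3 and at neopentyl‑like C2.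

Step 6
Reactants: 8 (2R,3S)‑3,7‑dimethyl‑1‑(phenylsulfanyl)oct‑6‑ene‑2,3‑diol; 4 [(4E,8E)‑10‑bromo‑5,9‑dimethyldeca‑4,8‑dien‑1‑yn‑1‑yl]trimethylsilane
Product: 11 (4E,8E,12S,13S)‑5,9,13,17‑tetramethyl‑1‑(trimethylsilyl)octadeca‑4,8,16‑trien‑1‑yne‑12,13‑diol, via trilithio intermediate 9 (not isolated), via phenylthio cuprate 10 (not isolated)
Conditions: n‑BuLi (2.05 equiv), THF, −78 °C; lithium 4,4′‑di‑tert‑butylbiphenylide (LiDBB, 2.1 equiv), −78 °C; CuBr·SMe2 (1.0 equiv), −78 °C; then 4, −78 to −40 °C; H2O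
Reagents that add atoms: none
Why: reductive lithiation of the alkyl phenyl sulfide (C–S cleavage by the arene radical anion) gives a β‑oxido primary alkyllithium that should resist elimination at −78 °C, and its mixed phenylthio(alkyl)cuprate should displace the primary allylic bromide (SN2) to join C9′ to C8′ without touching either stereocentre or the E olefins.

Step 7
Reactants: 11 (4E,8E,12S,13S)‑5,9,13,17‑tetramethyl‑1‑(trimethylsilyl)octadeca‑4,8,16‑trien‑1‑yne‑12,13‑diol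
Product: 12 (4E,8E,12S,13S)‑5,9,13,17‑tetramethyloctadeca‑4,8,16‑trien‑1‑yne‑12,13‑diol
Conditions: K2CO3 (0.2 equiv), MeOH, rt
Reagents that add atoms: none
Why: methoxide‑mediated protodesilylation of the alkynylsilane should free the terminal alkyne needed for regioselective benzannulation.

Step 8
Reactants: 13 (E)‑1‑bromoprop‑1‑ene; 14 hexacarbonylchromium
Product: 17 pentacarbonyl[(2E)‑1‑methoxybut‑2‑en‑1‑ylidene]chromium, via (E)‑prop‑1‑enyllithium 15 (not isolated), via lithium acylchromate 16 (not isolated)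
Conditions: t‑BuLi (2.0 equiv), Et2O, −78 °C; Cr(CO)6, Et2O, −78 °C to rt; then Me3OBF4, CH2Cl2, 0 °C
Reagents that add atoms: trimethyloxonium tetrafluoroborate, C[O+](C)C.F[B-](F)(F)F
Why: Fischer carbene synthesis, in which stereoretentive bromine–lithium exchange, addition of the vinyllithium to a CO ligand and O‑methylation of the acylchromate should give the (E)‑alkenyl(methoxy)carbene complex.

Step 9
Reactants: 12 (4E,8E,12S,13S)‑5,9,13,17‑tetramethyloctadeca‑4,8,16‑trien‑1‑yne‑12,13‑diol; 17 pentacarbonyl[(2E)‑1‑methoxybut‑2‑en‑1‑ylidene]chromium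
Product: 19 2‑[(2E,6E,10S,11S)‑10,11‑dihydroxy‑3,7,11,15‑tetramethylhexadeca‑2,6,14‑trien‑1‑yl]‑6‑methylcyclohexa‑2,5‑diene‑1,4‑dione, via 4‑methoxyphenol 18 (not isolated)
Conditions: 17 (1.3 equiv), THF (0.05 M), 50 °C; then (NH4)2Ce(NO3)6, MeCN/H2O, 0 °C, short contact
Reagents that add atoms: water, O
Why: Loss of one CO from 17 lets the terminal alkyne insert into the Cr=C bond with its unsubstituted carbon (ring C5) bonding to the carbene carbon (ring C4); CO insertion then gives a chromium‑bound dienylketene whose ketene carbon (C1) sits on the chain‑bearing carbon C6, 6π‑electrocyclisation onto the methyl‑bearing propenyl carbon closes C1–C2, tautomerisation gives 4‑methoxyphenol 18, and (NH4)2Ce(NO3)6 oxidatively demethylates 18 to the quinone with water supplying the C4 oxygen. The closest known reaction type is the Dötz benzannulation of alkenyl(alkoxy)carbene complexes of zerovalent chromium with alkynes, a formal [3+2+1] annulation, with its standard oxidative work‑up. The one ring formed is closed by 6π‑electrocyclic ring closure of the metal‑bound dienylketene. No stereocentre is created, and the (10′S,11′S)‑diol and the E olefins are spectators. The step needs regiocontrol in the alkyne insertion, secured by the steric difference between H and the CH2 chain of the terminal alkyne (the larger group ends next to the CO‑derived carbon, hence the 2,6‑pattern), and six‑ring rather than five‑ring annulation, which alkenyl(methoxy)carbene complexes in THF should favour.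

Compound list
1 | geranyl bromide, (2E)‑1‑bromo‑3,7‑dimethylocta‑2,6‑diene | CC(C)=CCC/C(C)=C/CBr | starting material
2 | [(4E)‑5,9‑dimethyldeca‑4,8‑dien‑1‑yn‑1‑yl]trimethylsilane | CC(C)=CCC/C(C)=C/CC#C[Si](C)(C)C | intermediate
3 | (2E,6E)‑2,6‑dimethyl‑10‑(trimethylsilyl)deca‑2,6‑dien‑9‑yn‑1‑ol | OC/C(C)=C/CC/C(C)=C/CC#C[Si](C)(C)C | intermediate
4 | [(4E,8E)‑10‑bromo‑5,9‑dimethyldeca‑4,8‑dien‑1‑yn‑1‑yl]trimethylsilane | BrC/C(C)=C/CC/C(C)=C/CC#C[Si](C)(C)C | intermediate
5 | nerol, (2Z)‑3,7‑dimethylocta‑2,6‑dien‑1‑ol | CC(C)=CCC/C(C)=C\CO | starting material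
6 | (2R,3S)‑2,3‑epoxynerol, [(2R,3S)‑3‑methyl‑3‑(4‑methylpent‑3‑en‑1‑yl)oxiran‑2‑yl]methanol | OC[C@H]1O[C@@]1(C)CCC=C(C)C | intermediate
7 | (2S)‑6‑methyl‑2‑[(2S)‑oxiran‑2‑yl]hept‑5‑en‑2‑ol (Payne isomer of 6, formed in the flask) | CC(C)=CCC[C@](C)(O)[C@@H]1CO1 | intermediate
8 | (2R,3S)‑3,7‑dimethyl‑1‑(phenylsulfanyl)oct‑6‑ene‑2,3‑diol | CC(C)=CCC[C@](C)(O)[C@@H](O)CSc1ccccc1 | intermediate
9 | dilithium (2S,3S)‑1‑lithio‑3,7‑dimethyloct‑6‑ene‑2,3‑bis(olate) (formed in the flask) | CC(C)=CCC[C@](C)(O[Li])[C@@H](O[Li])C[Li] | intermediate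
10 | lithium [(2R,3S)‑2,3‑bis(lithiooxy)‑3,7‑dimethyloct‑6‑en‑1‑yl](phenylsulfanyl)cuprate, monovalent copper (formed in the flask) | [Li+].CC(C)=CCC[C@](C)(O[Li])[C@@H](O[Li])C[Cu-]Sc1ccccc1 | intermediate
11 | (4E,8E,12S,13S)‑5,9,13,17‑tetramethyl‑1‑(trimethylsilyl)octadeca‑4,8,16‑trien‑1‑yne‑12,13‑diol | CC(C)=CCC[C@](C)(O)[C@@H](O)CC/C(C)=C/CC/C(C)=C/CC#C[Si](C)(C)C | intermediate
12 | (4E,8E,12S,13S)‑5,9,13,17‑tetramethyloctadeca‑4,8,16‑trien‑1‑yne‑12,13‑diol | CC(C)=CCC[C@](C)(O)[C@@H](O)CC/C(C)=C/CC/C(C)=C/CC#C | intermediate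
13 | (E)‑1‑bromoprop‑1‑ene | C/C=C/Br | starting material
14 | hexacarbonylchromium, Cr(CO)6 | O=C=[Cr](=C=O)(=C=O)(=C=O)(=C=O)=C=O | starting material
15 | (E)‑prop‑1‑enyllithium (formed in the flask) | C/C=C/[Li] | intermediate
16 | lithium pentacarbonyl[(2E)‑1‑oxidobut‑2‑en‑1‑ylidene]chromate (formed in the flask) | C/C=C/C(O[Li])=[Cr](=C=O)(=C=O)(=C=O)(=C=O)=C=O | intermediate
17 | pentacarbonyl[(2E)‑1‑methoxybut‑2‑en‑1‑ylidene]chromium | C/C=C/C(OC)=[Cr](=C=O)(=C=O)(=C=O)(=C=O)=C=O | intermediate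
18 | 2‑[(2E,6E,10S,11S)‑10,11‑dihydroxy‑3,7,11,15‑tetramethylhexadeca‑2,6,14‑trien‑1‑yl]‑4‑methoxy‑6‑methylphenol (formed in the flask) | CC(C)=CCC[C@](C)(O)[C@@H](O)CC/C(C)=C/CC/C(C)=C/Cc1cc(OC)cc(C)c1O | intermediate
19 | 2‑[(2E,6E,10S,11S)‑10,11‑dihydroxy‑3,7,11,15‑tetramethylhexadeca‑2,6,14‑trien‑1‑yl]‑6‑methylcyclohexa‑2,5‑diene‑1,4‑dione | CC(C)=CCC[C@](C)(O)[C@@H](O)CC/C(C)=C/CC/C(C)=C/CC1=CC(=O)C=C(C)C1=O | target

Total step count: 9.
Longest linear sequence: 6 steps (steps 1, 2, 3, 6, 7, 9, from geranyl bromide 1).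

Steps most likely to fail

Step 6. The β‑oxido organometallic may lose lithium oxide by β‑elimination before it couples. The cuprate may also attack the γ‑carbon of the allylic bromide (SN2′) or transfer an electron to it, which would give branched or homocoupled material. The fallback sets out from 8 and comes back at 11; it replaces the reductive lithiation by a sulfone‑stabilised carbanion. Chemoselective S‑oxidation of 8 (H2O2, (NH4)6Mo7O24 cat., EtOH, 0 °C) should give (2R,3S)‑3,7‑dimethyl‑1‑(phenylsulfonyl)oct‑6‑ene‑2,3‑diol F1. Its trianion (n‑BuLi, 3.1 equiv, THF/DMPU, −78 °C) is alkylated at carbon by bromide 4 to give (4E,8E,12R,13S)‑5,9,13,17‑tetramethyl‑11‑(phenylsulfonyl)‑1‑(trimethylsilyl)octadeca‑4,8,16‑trien‑1‑yne‑12,13‑diol F2 as a mixture of C11 epimers. Buffered sodium amalgam (Na/Hg, Na2HPO4, MeOH/THF, −20 °C) then removes the sulfonyl group and returns 11.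

Step 9. The cerium oxidant may cleave the unprotected vicinal diol, or the hydroxyl groups may intercept the ketene intermediate; five‑membered‑ring annulation may also compete with benzannulation. The fallback sets out from 12 and comes back at 19; it masks the diol through the annulation and oxidation, so it answers the hydroxyl‑related failures only. 2,2‑Dimethoxypropane and PPTS in CH2Cl2 should convert 12 into (4S,5S)‑5‑[(3E,7E)‑3,7‑dimethylundeca‑3,7‑dien‑10‑yn‑1‑yl]‑2,2,4‑trimethyl‑4‑(4‑methylpent‑3‑en‑1‑yl)‑1,3‑dioxolane F3. Benzannulation with 17 as in step 9 gives, in the flask, the 10′,11′‑O‑isopropylidene acetal of phenol 18 F4. Oxidation with (NH4)2Ce(NO3)6 gives the 10′,11′‑O‑isopropylidene acetal of quinone 19 F5, and 80% aqueous AcOH at 40 °C removes the acetonide and returns 19.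

Step 2. The oxidation may fail to discriminate between the terminal and the internal trisubstituted olefin, may attack the doubly activated C3 methylene between alkyne and olefin, or may run on to the enal. The fallback sets out from 1 and comes back at 3; it moves the oxidation to a substrate whose proximal olefin is deactivated by an allylic ester and brings the alkyne in afterwards. KOAc in DMF converts 1 into geranyl acetate F6 (also commercial). SeO2/t‑BuOOH should give (2E,6E)‑8‑hydroxy‑3,7‑dimethylocta‑2,6‑dien‑1‑yl acetate F7. Dihydropyran with PPTS gives (2E,6E)‑3,7‑dimethyl‑8‑(oxan‑2‑yloxy)octa‑2,6‑dien‑1‑yl acetate F8, and K2CO3 in MeOH frees (2E,6E)‑3,7‑dimethyl‑8‑(oxan‑2‑yloxy)octa‑2,6‑dien‑1‑ol F9. PBr3 gives 2‑{[(2E,6E)‑8‑bromo‑2,6‑dimethylocta‑2,6‑dien‑1‑yl]oxy}oxane F10, and LiC≡CSiMe3 in THF/DMPU gives trimethyl[(4E,8E)‑5,9‑dimethyl‑10‑(oxan‑2‑yloxy)deca‑4,8‑dien‑1‑yn‑1‑yl]silane F11. PPTS in MeOH removes the acetal and returns 3.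

Further compounds
F1 | step 6 | (2R,3S)‑3,7‑dimethyl‑1‑(phenylsulfonyl)oct‑6‑ene‑2,3‑diol | CC(C)=CCC[C@](C)(O)[C@@H](O)CS(=O)(=O)c1ccccc1
F2 | step 6 | (4E,8E,12R,13S)‑5,9,13,17‑tetramethyl‑11‑(phenylsulfonyl)‑1‑(trimethylsilyl)octadeca‑4,8,16‑trien‑1‑yne‑12,13‑diol, C11 epimers | CC(C)=CCC[C@](C)(O)[C@@H](O)C(C/C(C)=C/CC/C(C)=C/CC#C[Si](C)(C)C)S(=O)(=O)c1ccccc1
F3 | step 9 | (4S,5S)‑5‑[(3E,7E)‑3,7‑dimethylundeca‑3,7‑dien‑10‑yn‑1‑yl]‑2,2,4‑trimethyl‑4‑(4‑methylpent‑3‑en‑1‑yl)‑1,3‑dioxolane | CC(C)=CCC[C@]1(C)OC(C)(C)O[C@H]1CC/C(C)=C/CC/C(C)=C/CC#C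
F4 | step 9 | 10′,11′‑O‑isopropylidene acetal of phenol 18 | CC(C)=CCC[C@]1(C)OC(C)(C)O[C@H]1CC/C(C)=C/CC/C(C)=C/Cc1cc(OC)cc(C)c1O
F5 | step 9 | 10′,11′‑O‑isopropylidene acetal of quinone 19 | CC(C)=CCC[C@]1(C)OC(C)(C)O[C@H]1CC/C(C)=C/CC/C(C)=C/CC2=CC(=O)C=C(C)C2=O
F6 | step 2 | geranyl acetate, (2E)‑3,7‑dimethylocta‑2,6‑dien‑1‑yl acetate | CC(C)=CCC/C(C)=C/COC(C)=O
F7 | step 2 | (2E,6E)‑8‑hydroxy‑3,7‑dimethylocta‑2,6‑dien‑1‑yl acetate | OC/C(C)=C/CC/C(C)=C/COC(C)=O
F8 | step 2 | (2E,6E)‑3,7‑dimethyl‑8‑(oxan‑2‑yloxy)octa‑2,6‑dien‑1‑yl acetate | C1CCC(OC/C(C)=C/CC/C(C)=C/COC(C)=O)OC1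
F9 | step 2 | (2E,6E)‑3,7‑dimethyl‑8‑(oxan‑2‑yloxy)octa‑2,6‑dien‑1‑ol | C1CCC(OC/C(C)=C/CC/C(C)=C/CO)OC1
F10 | step 2 | 2‑{[(2E,6E)‑8‑bromo‑2,6‑dimethylocta‑2,6‑dien‑1‑yl]oxy}oxane | C1CCC(OC/C(C)=C/CC/C(C)=C/CBr)OC1
F11 | step 2 | trimethyl[(4E,8E)‑5,9‑dimethyl‑10‑(oxan‑2‑yloxy)deca‑4,8‑dien‑1‑yn‑1‑yl]silane | C1CCC(OC/C(C)=C/CC/C(C)=C/CC#C[Si](C)(C)C)OC1
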